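The data come from a simulation for substances that don't exist, noise included.

Between the eta and beta runs one quantity stays put: the concentration of L made per minute.

all flasks: X 110 mM (held); Q 16 mM
- eta: J 1.1 M; D 0.040 M; run made earlier
- beta: J 1.8 M; D 0.040 M; run made earlier
- flask: J 0.80 M; D 0.0400 M; time 6.0 min

| run | time / min | L / % | J / % |
|---|---|---|---|
| eta | 1.33 | 20.1 | 76.4 |
| eta | 2.50 | 37.7 | 57.3 |
| eta | 4.00 | 60.6 | 34.6 |
| eta | 5.00 | 75.3 | 19.9 |
| beta | 0.417 | 3.5 | 93.7 |
| beta | 0.833 | 7.5 | 89.6 |
| beta | 2.00 | 18.9 | 78.6 |
| beta | 5.00 | 46.0 | 50.6 |

(readings scatter by 0.3 percentage points)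

- at the start none of Z is dissolved
- reactions considered so far: X <-> Z; J + Z + Q -> Q + L; J + Z -> G; J + D -> E

- dawn: doubling the transfer coefficient of X, all else as stated
- noon: doubling the amount of Q, all else as stated
- winter: doubling the saturation concentration of X, all else as stated

1. L at 6.0 min, in percent of the J charged
2. the change that raises the amount of L at 6.0 min, in percent of the J charged most ("none" if none brings more than 2 percentage points) (dawn / noon / winter / none)
3. amount of L at 6.0 min, in percent of the J charged, after noon

At 5.00 min the eta run shows 75.3% L and the beta run 46.0%, so the run charged with more J looks slower. Yet cL is 0.828 M in eta and 0.828 M in beta. I therefore replace the eta curve by its mean slope and call this the feed, cL divided by time: 0.166 M/min. The error in doing so is small: the eta reading at 1.33 min gives 0.166 M/min, and at 5.00 min cJ is down to 0.219 M. Over that range the readings of L look zero-order in J, though eta and beta both ran with 16 mM of Q.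

At that last eta reading, the J found in neither J nor L reads 0.0528 M, more than the 0.040 M of D charged. If the flask loses the same, its cap on L is 93.4% of the J charged. The feed reaches that cap at 4.51 min, earlier than 6.0 min, so I expect L near the cap, and a faster feed should gain little.

The forecast gives 93% (90.5% to 94.5%), best change none, and 93.3% (91% to 95%) after noon: “The yield is capped by J lost early, not by rate.”

    X ⇌ Z, rate k1*(csat - [Z]) (kL = 0.0260 /s)
    J + Z + Q → Q + L (k = 270 /M²/s)
    J + Z → G (k = 0.110 /M/s)
    J + D → E (k = 0.380 /M/s)

The flask gives 92.6%; the best change is none: noon adds 1.2 percentage points, less than the 2 points required, and reaches 93.8%. At 6.00 min the flask holds 0% J, with 5.00% as E and 2.36% as G. For the same flask stopped at 1.5 min, the feed gives 31.1% of the J charged as L, and that flask holds 30.9%.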